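Readings and results were generated by integration for substances that don't exist, and the scatter is random.

Read at its last time, 120 min, the north run holds 17% product, and the question is what that reading is worth for a flask read hours later.

| setting | north-east | south-west | north | Monday's | Tuesday's |
|---|---|---|---|---|---|
| solid substrate | 0.10 M | 0.10 M | 0.10 M | 0.10 M | 0.10 M |
| enzyme | 0.075 mM | 0.16 mM | 0.26 mM | 0.10 mM | 0.30 mM |
| remark | run made earlier | run made earlier | run made earlier |  |  |
| time |  |  |  | 2.5 h | 8.0 h |

- north-east (time / min: product / %): 8.00: 0; 15.0: 0; 30.0: 0; 60.0: 2; 120: 8
- south-west (time / min: product / %): 8.00: 4; 15.0: 0; 30.0: 2; 60.0: 4; 120: 11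
- north (time / min: product / %): 20.0: 0; 40.0: 2; 60.0: 3; 80.0: 9; 120: 17

(each reading ± 1.5 percentage points)

- as a solid, counted per litre of solution: solid substrate
- what was read earlier has a scatter of 1.5 percentage points, one standard deviation
- at the start none of the solid substrate is in solution
- what has only dissolved of solid substrate counts as not reacted

* which one finishes higher in amount of product, in percent of the solid substrate charged ("neither" within 2 percentage points) (Monday's / Tuesday's / neither)
* amount of product at the end, in percent of the solid substrate charged, Monday's
* amount of product at the end, in percent of the solid substrate charged, Tuesday's

I picture the solid substrate dissolving and the enzyme acting on what has dissolved. The north run climbs 0.0120 M/h between its last two readings; call this climb of [product] per hour the late flow. Tuesday's enzyme, 0.30 mM, lies near the north run's 0.26 mM, so I carry this flow on to 8.0 h and get 89.0%; at this flow, a charge of 0.10 M takes 8.33 h.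

But the curves bend upward, and growth with the square of time would carry the north run through its whole charge by 4.85 h, sooner than Tuesday's reading. Against that, the north run's interval before gave 0.0180 M/h, so its readings show no further climb, though the late flow itself is uncertain by about 0.00318 M/h. The north-east run's late flow reads 0.00600 M/h, so from that run to the north run the enzyme grows 3.47-fold while the late flow, as read, merely doubles. I read this as dissolving taking over as the rate-limiting step, which gives a line, not a parabola. You may still object that a shrinking solid slows the flow; the runs stop at 17%, so I can't compute that away, and I keep my figure.

Monday's, at 0.10 mM, stands near the north-east run, whose late flow carried to 2.5 h gives 11.0%, a low figure since Monday's has more enzyme.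

The forecast names Tuesday's, with 14% for Monday's and 80% for Tuesday's, lower than my 89.0%, since “shrinking solid, enzyme decay or inhibition may slow it”. The flasks give Tuesday's, with 13.0% for Monday's and 92.3% for Tuesday's.

    starting material + enzyme → product + enzyme, rate k1*[starting material]^2*[enzyme]/(1 + ([starting material]/Kh1)^2) (0.140 M, k = 1.50 × 10⁵ /M²/h)
    solid substrate ⇌ starting material, rate k2*(cs2 - [starting material]) while solid is left; crystals form when [starting material] > cs2 (solubility = 0.0620 M, k = 0.350 /h)

Take the neighbour of Tuesday's charged with 0.40 M of solid substrate, enzyme and time held. The late flow is counted per litre, so the larger charge enters as a divisor: clearing it takes 33.3 h, well beyond 8.0 h, and the line gives 22.3% of the charge. The flask gives 26.8%, more than the line. That is 0.107 M of product against Tuesday's 0.0923 M, with 68.5% of the neighbour's charge still solid.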